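**Retrosynthetic overview**
- Dicitrinone H is cut at the bond between the bridging CH(CH3) carbon and C7 of the quinone methide half: decarboxycitrinin (nucleophile) plus an o-quinone methide generated from the 7-(1-tosylethyl) lactone half.
- Both halves come from one lactone, (3R,4S)-6,8-dihydroxy-3,4,5-trimethylisochroman-1-one: reduction/dehydration gives the pyran quinone methide, and sulfonylalkylation at C7 gives the electrophile.
- The lactone is built from acyclic pieces: a Chan-type bis-silyloxy diene (from methyl 3-oxopentanoate) and a chiral 5-silyloxy alkynoate undergo Diels–Alder benzannulation, aromatisation and lactonisation in one pot.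
- The alkynoate comes from (R)-but-3-yn-2-ol, acetaldehyde and methyl chloroformate; a Marshall propargylation sets both ring stereocentres.
- Ring order: the benzene ring and δ-lactone ring form together (step 6); the pyran ring of the quinone methide half is the same heterocycle after redox adjustment (step 7); the final coupling forms no ring.

Assumption: "Dicitrtinone H" is read as dicitrinone H, and the given SMILES (3R,4S in both halves, bridging carbon R) defines the target.

**Route**

Step 1
Reactants: 1 (R)-but-3-yn-2-ol
Product: 2 (R)-but-3-yn-2-yl methanesulfonate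
Conditions: MeSO2Cl, Et3N, CH2Cl2, −78 → 0 °C
Reagents that add atoms: methanesulfonyl chloride, CS(=O)(=O)Cl
Why: O-sulfonylation of the secondary propargylic alcohol leaves the C–O bond intact, so the R configuration is retained and a leaving group for anti SN2′ substitution is installed.

Step 2
Reactants: 2 (R)-but-3-yn-2-yl methanesulfonate; 3 acetaldehyde
Product: 5 (2R,3S)-3-methylpent-4-yn-2-ol, via allenylzinc reagent 4 (not isolated)
Conditions: Pd(OAc)2 (5 mol %), PPh3 (5 mol %), Et2Zn (3 equiv), 3 (2 equiv), THF, −78 → −20 °C; 1 M HCl work-up; careful distillation (volatile product)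
Reagents that add atoms: diethylzinc, CC[Zn]CC (ethylzinc unit carried only by intermediate 4)
Why: Marshall propargylation, in which anti SN2′ oxidative addition of zerovalent palladium and transmetalation give the axially chiral allenylzinc 4, which adds to acetaldehyde through a closed SE2′ transition state, so the methyl-bearing carbon is set S by chirality transfer (net inversion) and the carbinol carbon R by the anti preference (about 6:1 expected for this small aldehyde, the syn isomer being removed after step 6).

Step 3
Reactants: 5 (2R,3S)-3-methylpent-4-yn-2-ol; 6 methyl chloroformate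
Product: 8 methyl (4S,5R)-4-methyl-5-(triethylsilyloxy)hex-2-ynoate, via triethylsilyl ether 7 (not isolated)
Conditions: n-BuLi (1.0 equiv), THF, −78 °C; Et3SiCl, −78 → 0 °C; n-BuLi (1.1 equiv), −78 °C; then 6, −78 → −30 °C; pH 7 buffer work-up
Reagents that add atoms: chlorotriethylsilane, CC[Si](Cl)(CC)CC
Why: Alkoxide O-silylation followed by acetylide C-acylation (alkynoate synthesis) touches neither stereocentre and masks the hydroxyl for the cycloaddition.

Step 4
Reactants: 9 methyl 3-oxopentanoate
Product: 10 methyl 3-(trimethylsilyloxy)pent-2-enoate (E/Z mixture)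
Conditions: Me3SiCl, Et3N, hexane, rt, 48 h
Reagents that add atoms: chlorotrimethylsilane, C[Si](C)(C)Cl
Why: Silyl enol ether formation by O-silylation of the enol form of the β-keto ester.

Step 5
Reactants: 10 methyl 3-(trimethylsilyloxy)pent-2-enoate
Product: 11 (3Z)-1-methoxy-1,3-bis(trimethylsilyloxy)penta-1,3-diene
Conditions: LiN(i-Pr)2 (commercial solution), THF, −78 °C; Me3SiCl, −78 → 0 °C; filtration under argon, used without chromatography
Reagents that add atoms: chlorotrimethylsilane, C[Si](C)(C)Cl
Why: γ-Deprotonation to the extended dienolate and O-silylation gives the Chan-type diene with the terminal methyl group on the outside, as a Diels–Alder diene needs.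

Step 6
Reactants: 8 methyl (4S,5R)-4-methyl-5-(triethylsilyloxy)hex-2-ynoate; 11 (3Z)-1-methoxy-1,3-bis(trimethylsilyloxy)penta-1,3-diene
Product: 14 (3R,4S)-6,8-dihydroxy-3,4,5-trimethylisochroman-1-one, via Diels–Alder cycloadduct 12 (not isolated), via hydroxy ester 13 (not isolated)
Conditions: 11 (2.5 equiv), PhMe, 120 °C, sealed tube, 36 h; then CF3CO2H/H2O (20:1), CH2Cl2, 0 → 40 °C; chromatography, then recrystallisation (removes the cis-3,4-dimethyl isomer)
Reagents that add atoms: none
Why: Regioselective Diels–Alder benzannulation (nucleophilic diene terminus to the β-carbon of the alkynoate) followed by acid-triggered desilylation, loss of methanol to the resorcylate and lactonisation with retention at the carbinol carbon builds the benzene ring and the δ-lactone ring in one operation and carries C3 (R) and C4 (S) over unchanged from 8.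

Step 7
Reactants: 14 (3R,4S)-6,8-dihydroxy-3,4,5-trimethylisochroman-1-one
Product: 16 (3R,4S)-6-hydroxy-3,4,5-trimethyl-3,4-dihydro-8H-isochromen-8-one (decarboxycitrinin), via lactol 15 (not isolated)
Conditions: i-Bu2AlH (4.5 equiv), CH2Cl2/THF, −78 → −40 °C; then 1 M HCl, rt
Reagents that add atoms: none
Why: Partial lactone-to-lactol reduction (the two phenols are first converted into aluminium phenoxides) followed by acid-induced dehydration of the lactol to the quinone methide leaves both stereocentres untouched.

Step 8
Reactants: 14 (3R,4S)-6,8-dihydroxy-3,4,5-trimethylisochroman-1-one; 3 acetaldehyde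
Product: 18 (3R,4S)-6,8-dihydroxy-3,4,5-trimethyl-7-[1-(4-methylbenzenesulfonyl)ethyl]isochroman-1-one, via benzylic alcohol 17 (not isolated)
Conditions: p-TolSO2Na (1.5 equiv), 3 (3 equiv), HCO2H/H2O (2:1), rt, 24 h
Reagents that add atoms: sodium 4-methylbenzenesulfinate, Cc1ccc(cc1)S(=O)[O-].[Na+]
Why: Acid-mediated hydroxyalkylation at C7, the only free ring position, and sulfinate trapping of the derived o-quinone methide (three-component sulfone synthesis) give a stable o-quinone methide precursor whose new carbon is an epimer mixture that is erased in step 9.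

Step 9
Reactants: 18 (3R,4S)-6,8-dihydroxy-3,4,5-trimethyl-7-[1-(4-methylbenzenesulfonyl)ethyl]isochroman-1-one; 16 decarboxycitrinin
Product: 20 dicitrinone H, via o-quinone methide 19 (not isolated)
Conditions: quinine- or quinidine-derived squaramide (9-amino-9-deoxy-epi-quinine or -epi-quinidine N-[3,5-bis(trifluoromethyl)phenyl]squaramide, 10 mol %; one pseudoenantiomer, selected for the R bridging carbon), 16 (1.5 equiv), 5% aq. Na2CO3, CH2Cl2, 0 °C; pH 5 buffer work-up
Reagents that add atoms: none
Why: Base-induced 1,4-elimination of sulfinate gives o-quinone methide 19, and asymmetric Michael addition of the vinylogous acid 16 through C7 inside the hydrogen-bonded bifunctional catalyst sets the bridging stereocentre under catalyst control, because the ring stereocentres are too remote to bias the face (the R sense with the selected catalyst must be confirmed against natural material).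

**Compound list**
1 | (R)-but-3-yn-2-ol | C#C[C@@H](C)O | starting material
2 | (R)-but-3-yn-2-yl methanesulfonate | C#C[C@@H](C)OS(C)(=O)=O | intermediate
3 | acetaldehyde | CC=O | starting material
4 | (P)-(buta-1,2-dien-1-yl)(ethyl)zinc, axially chiral allenylzinc | [H]C(C)=[C@]=C([H])[Zn]CC | intermediate (not isolated)
5 | (2R,3S)-3-methylpent-4-yn-2-ol | C#C[C@H](C)[C@@H](C)O | intermediate
6 | methyl chloroformate | COC(=O)Cl | starting material
7 | triethyl{[(2R,3S)-3-methylpent-4-yn-2-yl]oxy}silane | C#C[C@H](C)[C@@H](C)O[Si](CC)(CC)CC | intermediate (not isolated)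
8 | methyl (4S,5R)-4-methyl-5-(triethylsilyloxy)hex-2-ynoate | COC(=O)C#C[C@H](C)[C@@H](C)O[Si](CC)(CC)CC | intermediate
9 | methyl 3-oxopentanoate | CCC(=O)CC(=O)OC | starting material
10 | methyl 3-(trimethylsilyloxy)pent-2-enoate (E/Z mixture) | CCC(O[Si](C)(C)C)=CC(=O)OC | intermediate
11 | (3Z)-1-methoxy-1,3-bis(trimethylsilyloxy)penta-1,3-diene | C/C=C(\O[Si](C)(C)C)C=C(OC)O[Si](C)(C)C | intermediate
12 | methyl 6-methoxy-3-methyl-2-[(2S,3R)-3-(triethylsilyloxy)butan-2-yl]-4,6-bis(trimethylsilyloxy)cyclohexa-1,4-diene-1-carboxylate (ring epimers) | COC(=O)C1=C([C@H](C)[C@@H](C)O[Si](CC)(CC)CC)C(C)C(O[Si](C)(C)C)=CC1(OC)O[Si](C)(C)C | intermediate (not isolated)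
13 | methyl 2,4-dihydroxy-6-[(2S,3R)-3-hydroxybutan-2-yl]-5-methylbenzoate | COC(=O)c1c(O)cc(O)c(C)c1[C@H](C)[C@@H](C)O | intermediate (not isolated)
14 | (3R,4S)-6,8-dihydroxy-3,4,5-trimethylisochroman-1-one | O=C1O[C@H](C)[C@@H](C)c2c(C)c(O)cc(O)c12 | intermediate
15 | (3R,4S)-3,4,5-trimethylisochromane-1,6,8-triol (C1 epimers) | OC1O[C@H](C)[C@@H](C)c2c(C)c(O)cc(O)c12 | intermediate (not isolated)
16 | (3R,4S)-6-hydroxy-3,4,5-trimethyl-3,4-dihydro-8H-isochromen-8-one (decarboxycitrinin) | CC1=C2C(=CO[C@H](C)[C@H]2C)C(=O)C=C1O | intermediate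
17 | (3R,4S)-6,8-dihydroxy-7-(1-hydroxyethyl)-3,4,5-trimethylisochroman-1-one (carbinol epimers) | O=C1O[C@H](C)[C@@H](C)c2c(C)c(O)c(C(C)O)c(O)c12 | intermediate (not isolated)
18 | (3R,4S)-6,8-dihydroxy-3,4,5-trimethyl-7-[1-(4-methylbenzenesulfonyl)ethyl]isochroman-1-one (sulfone epimers) | O=C1O[C@H](C)[C@@H](C)c2c(C)c(O)c(C(C)S(=O)(=O)c3ccc(C)cc3)c(O)c12 | intermediate
19 | (3R,4S)-7-ethylidene-8-hydroxy-3,4,5-trimethyl-3,4-dihydro-1H-isochromene-1,6(7H)-dione (E/Z) | CC=C1C(=O)C(C)=C2C(=C1O)C(=O)O[C@H](C)[C@H]2C | intermediate (not isolated)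
20 | dicitrinone H, (3R,4S)-6,8-dihydroxy-7-{(1R)-1-[(3R,4S)-6-hydroxy-3,4,5-trimethyl-8-oxo-4,8-dihydro-3H-isochromen-7-yl]ethyl}-3,4,5-trimethylisochroman-1-one | CC1=C2C(=CO[C@H](C)[C@H]2C)C(=O)C([C@H](C)c2c(O)c(C)c3c(c2O)C(=O)O[C@H](C)[C@H]3C)=C1O | target

**Step count and risks**

Total step count: 9. Longest linear sequence: 6 steps (1 → 2 → 3 → 6 → 7 or 8 → 9).

Most likely to fail, step 6: the thermal cycloaddition joins a methyl-bearing diene terminus to an alkyne carbon carrying a secondary alkyl group, so it may be too slow before the diene decomposes. The fallback sets out from 8 and 9 and builds the arene by an anionic Michael–Claisen annulation instead of a pericyclic step. Compound 9 is deprotonated twice (NaH, then n-BuLi, THF, 0 °C) to the sodium lithium dianion of methyl 3-oxopentanoate F1. Its γ-carbon adds to the β-carbon of 8 at −78 → 0 °C, and the resulting ester allenolate closes onto the methyl ester of the keto ester unit. Enolisation then gives methyl 2,4-dihydroxy-5-methyl-6-[(2S,3R)-3-(triethylsilyloxy)butan-2-yl]benzoate F2. Aqueous CF3CO2H removes the silyl group and the sequence comes back to the route at 13, which lactonises to 14 as before.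

Second, step 9: the bridging stereocentre rests on catalyst control alone, and dimerisation of 19 competes. The fallback sets out from 14 and moves the coupling to a Brønsted-acid ion-pair manifold with a different precursor. Fries-type C-acetylation of 14 (Ac2O, BF3·OEt2, 80 °C) gives (3R,4S)-7-acetyl-6,8-dihydroxy-3,4,5-trimethylisochroman-1-one F5. Reduction (NaBH4, CeCl3·7H2O, MeOH, −40 °C) brings it back to the route at 17, used crude. The chiral phosphoric acid (R)-3,3′-bis(2,4,6-triisopropylphenyl)-1,1′-binaphthyl-2,2′-diyl hydrogen phosphate (10 mol %, PhMe, 4 Å sieves, 0 °C) then dehydrates 17 to phosphate-bound 19, which is captured by 16 to give 20.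

Third, step 7: the lactone carbonyl is chelated and electronically deactivated by two phenoxides, so reduction may stall or overshoot. The fallback sets out from 14 and uses a protect–reduce–unmask sequence. Silylation (t-BuMe2SiOSO2CF3, 2,6-lutidine, CH2Cl2) gives (3R,4S)-6,8-bis(tert-butyldimethylsilyloxy)-3,4,5-trimethylisochroman-1-one F3. Reduction with i-Bu2AlH (1.2 equiv, −78 °C) gives (3R,4S)-6,8-bis(tert-butyldimethylsilyloxy)-3,4,5-trimethylisochroman-1-ol F4. HF·pyridine in THF then removes both silyl groups and the sequence comes back to the route at 15, which dehydrates to 16 on acidification.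

**Further compounds**
F1 | step 6 | sodium lithium dianion of methyl 3-oxopentanoate | CC=C([O-])C=C([O-])OC.[Na+].[Li+]
F2 | step 6 | methyl 2,4-dihydroxy-5-methyl-6-[(2S,3R)-3-(triethylsilyloxy)butan-2-yl]benzoate | COC(=O)c1c(O)cc(O)c(C)c1[C@H](C)[C@@H](C)O[Si](CC)(CC)CC
F3 | step 7 | (3R,4S)-6,8-bis(tert-butyldimethylsilyloxy)-3,4,5-trimethylisochroman-1-one | O=C1O[C@H](C)[C@@H](C)c2c(C)c(O[Si](C)(C)C(C)(C)C)cc(O[Si](C)(C)C(C)(C)C)c12
F4 | step 7 | (3R,4S)-6,8-bis(tert-butyldimethylsilyloxy)-3,4,5-trimethylisochroman-1-ol (C1 epimers) | OC1O[C@H](C)[C@@H](C)c2c(C)c(O[Si](C)(C)C(C)(C)C)cc(O[Si](C)(C)C(C)(C)C)c12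
F5 | step 9 | (3R,4S)-7-acetyl-6,8-dihydroxy-3,4,5-trimethylisochroman-1-one | CC(=O)c1c(O)c(C)c2c(c1O)C(=O)O[C@H](C)[C@H]2C
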